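**Strategy.** The route rests on disconnecting the pyrrole ring (ring B) of the 6-bromoindole at C3–C3a and N1–C2. C2 and C3 of that indole are treated as the two carbons of an alkyne already attached to imidazole C4, while C3a, N1 and the C6 bromine come from 5-bromo-2-iodoaniline. A Larock heteroannulation therefore joins the bromoarene to a preformed indolyl-imidazole and closes ring B in one operation, with a silyl group steering the regiochemistry. The precursor is a 2-(1-Boc-indol-3-yl)-1-SEM-imidazole carrying a triethylsilylethynyl group at C4, assembled by Sonogashira and Negishi couplings. One acid treatment then removes silyl, Boc and SEM.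

Key step: step 4

Remark on the chemistry: the two imidazole nitrogens of the target are tautomerically equivalent, so SEM ([2-(trimethylsilyl)ethoxy]methyl) is placed on the nitrogen remote from the alkyne to keep the alkyne terminus unhindered. The alkyne cap is triethylsilyl for stability to carbonate, and the spectator indole nitrogen carries Boc so that a single acid step unmasks everything.

**Step 1**
Reactants: 1 4-iodo-1H-imidazole
Product: 2 4-iodo-1-SEM-1H-imidazole
Conditions: NaH, SEMCl, THF, 0 °C to rt; chromatography to remove the minor 5-iodo isomer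
Reagents that add atoms: [2-(trimethylsilyl)ethoxy]methyl chloride (SEMCl), C[Si](C)(C)CCOCCl
Why: N-alkylation of the imidazolide anion should occur mainly at the nitrogen remote from iodine, which is both less hindered and less deactivated, so the 1,4-isomer is expected as the main product.

**Step 2**
Reactants: 2 4-iodo-1-SEM-1H-imidazole; 3 ethynyl(triethyl)silane
Product: 4 4-[(triethylsilyl)ethynyl]-1-SEM-1H-imidazole
Conditions: PdCl2(PPh3)2, CuI, Et3N, THF, 50 °C
Reagents that add atoms: none
Why: Sonogashira coupling of a heteroaryl iodide with a silyl-capped terminal alkyne is routine, and the silyl cap prevents a second coupling.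

**Step 3**
Reactants: 4 4-[(triethylsilyl)ethynyl]-1-SEM-1H-imidazole; 5 tert-butyl 3-iodo-1H-indole-1-carboxylate
Product: 8 tert-butyl 3-{4-[(triethylsilyl)ethynyl]-1-SEM-1H-imidazol-2-yl}-1H-indole-1-carboxylate, via 2-lithioimidazole 6 (not isolated), via imidazol-2-ylzinc chloride 7 (not isolated)
Conditions: n-BuLi, THF, −78 °C; ZnCl2, −78 °C to rt; then 5, Pd(PPh3)4, 60 °C
Reagents that add atoms: none
Why: C2–H is the only strongly acidic position of a 1-SEM-imidazole, so directed lithiation is unambiguous; transmetalation to zinc gives a nucleophile that tolerates the Boc carbamate, and Negishi coupling with the 3-iodoindole should form the imidazole C2–indole C3 bond.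

**Step 4**
Reactants: 8 tert-butyl 3-{4-[(triethylsilyl)ethynyl]-1-SEM-1H-imidazol-2-yl}-1H-indole-1-carboxylate; 9 5-bromo-2-iodoaniline
Product: 10 tert-butyl 3-{4-[6-bromo-2-(triethylsilyl)-1H-indol-3-yl]-1-SEM-1H-imidazol-2-yl}-1H-indole-1-carboxylate
Conditions: Pd(OAc)2, LiCl, Na2CO3, DMF, 100 °C
Reagents that add atoms: none
Why: Pd(OAc)2 is reduced in the flask to zerovalent palladium, which inserts into the C–I bond of 9; the arylpalladium then adds syn across the alkyne of 8 so that the aryl carbon (future C3a) bonds to the imidazolyl-bearing carbon (future C3) and palladium sits on the silyl-bearing carbon (future C2). The aniline nitrogen replaces halide on the vinylpalladium to give a six-membered azapalladacycle, and C–N reductive elimination forms N1–C2. The closest known reaction type is the Larock indole synthesis with aryl(silyl)alkynes, which gives 2-silyl-3-arylindoles. Ring B is closed as a formal [3+2] heteroannulation, its last bond arising by reductive elimination from the palladacycle, not by direct attack of nitrogen on the alkyne. No stereocenter is formed. Regioselectivity should be secured by the bulky triethylsilyl group, which takes the position next to palladium and hence next to nitrogen while the small imidazol-4-yl group (SEM on the remote nitrogen) goes to C3, and chemoselectivity by the much faster oxidative addition of the aryl iodide than of the aryl bromide under phosphine-free conditions.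

**Step 5**
Reactants: 10 tert-butyl 3-{4-[6-bromo-2-(triethylsilyl)-1H-indol-3-yl]-1-SEM-1H-imidazol-2-yl}-1H-indole-1-carboxylate
Product: 11 nortopsentin C
Conditions: 3 M aq HCl, EtOH, 80 °C; then aq NH3
Reagents that add atoms: none
Why: Acid should effect ipso-protodesilylation of the 2-silylindole, acidolysis of the Boc carbamate and solvolysis of the imidazole N,O-acetal (SEM) in one pot, with ethanol trapping the released formaldehyde and the protonated imidazole deactivating both indoles toward side reactions.

**Compound list**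
1 | 4-iodo-1H-imidazole | Ic1c[nH]cn1 | starting material
2 | 4-iodo-1-{[2-(trimethylsilyl)ethoxy]methyl}-1H-imidazole | C[Si](C)(C)CCOCn1cnc(I)c1 | intermediate
3 | ethynyl(triethyl)silane (triethylsilylacetylene) | CC[Si](CC)(CC)C#C | starting material
4 | 4-[(triethylsilyl)ethynyl]-1-{[2-(trimethylsilyl)ethoxy]methyl}-1H-imidazole | CC[Si](CC)(CC)C#Cc1cn(COCC[Si](C)(C)C)cn1 | intermediate
5 | tert-butyl 3-iodo-1H-indole-1-carboxylate | CC(C)(C)OC(=O)n1cc(I)c2ccccc21 | starting material
6 | {4-[(triethylsilyl)ethynyl]-1-SEM-imidazol-2-yl}lithium | [Li]c1nc(C#C[Si](CC)(CC)CC)cn1COCC[Si](C)(C)C | intermediate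
7 | chloro{4-[(triethylsilyl)ethynyl]-1-SEM-imidazol-2-yl}zinc | Cl[Zn]c1nc(C#C[Si](CC)(CC)CC)cn1COCC[Si](C)(C)C | intermediate
8 | tert-butyl 3-{4-[(triethylsilyl)ethynyl]-1-SEM-1H-imidazol-2-yl}-1H-indole-1-carboxylate | CC[Si](CC)(CC)C#Cc1cn(COCC[Si](C)(C)C)c(-c2cn(C(=O)OC(C)(C)C)c3ccccc23)n1 | intermediate
9 | 5-bromo-2-iodoaniline | Nc1cc(Br)ccc1I | starting material
10 | tert-butyl 3-{4-[6-bromo-2-(triethylsilyl)-1H-indol-3-yl]-1-SEM-1H-imidazol-2-yl}-1H-indole-1-carboxylate | CC[Si](CC)(CC)c1[nH]c2cc(Br)ccc2c1-c1cn(COCC[Si](C)(C)C)c(-c2cn(C(=O)OC(C)(C)C)c3ccccc23)n1 | intermediate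
11 | nortopsentin C, 6-bromo-3-[2-(1H-indol-3-yl)-1H-imidazol-4-yl]-1H-indole | Brc1ccc2c(-c3c[nH]c(-c4c[nH]c5ccccc45)n3)c[nH]c2c1 | target

**Total step count:** 5. **Longest linear sequence:** 5 steps (1 → 2 → 4 → 8 → 10 → 11).

**Steps most likely to fail**

Step 4. The alkyne may insert in the wrong orientation, carbonate may strip the alkynyl silyl group before insertion, the crowded, nitrogen-chelating alkyne may insert slowly, or oxidative addition may continue at C–Br and give oligomers. Partial thermal loss of Boc would be harmless, since step 5 removes it. The fallback gives up the annulation and forms the indole C3–imidazole C4 bond by cross-coupling; it sets out from 2 and returns at 11.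
- Commercial 6-bromoindole is iodinated at C3 (I2, KOH, DMF) to 6-bromo-3-iodo-1H-indole F1 and silylated on nitrogen (NaH, TIPSCl, THF) to 6-bromo-3-iodo-1-(triisopropylsilyl)indole F2.
- Iodide 2 undergoes iodine–magnesium exchange (i-PrMgCl·LiCl, THF, −10 °C) to chloro(1-SEM-imidazol-4-yl)magnesium F3, and ZnCl2 converts this into chloro(1-SEM-imidazol-4-yl)zinc F4.
- Negishi coupling of F4 with F2 (Pd(PPh3)4, THF, 40 °C), selective for C–I over C–Br, should give 6-bromo-3-(1-SEM-imidazol-4-yl)-1-(triisopropylsilyl)indole F5.
- LDA (THF, −78 °C) leaves the aryl bromide untouched and is kept from indole C2 by the silyl group; it lithiates imidazole C2 to 6-bromo-3-(2-lithio-1-SEM-imidazol-4-yl)-1-(triisopropylsilyl)indole F6.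
- ZnCl2 gives chloro{4-[6-bromo-1-(triisopropylsilyl)indol-3-yl]-1-SEM-imidazol-2-yl}zinc F7, and Negishi coupling with 5 (Pd(PPh3)4, THF, 60 °C) gives tert-butyl 3-{4-[6-bromo-1-(triisopropylsilyl)indol-3-yl]-1-SEM-imidazol-2-yl}indole-1-carboxylate F8.
- The conditions of step 5 remove Boc, SEM and the N-silyl group and deliver 11.

Step 3. Transmetalation of the azol-2-ylzinc chloride to palladium may be slow, the organometallic may be protonated by adventitious water, or residual organolithium may attack the Boc group. The fallback reverses the polarity of the coupling; it sets out from 4 and returns at 8. Lithio species 6 (n-BuLi, THF, −78 °C) is quenched with I2 to 2-iodo-1-SEM-4-[(triethylsilyl)ethynyl]imidazole F9. Its activated C2–I bond is then coupled with commercial tert-butyl 3-(4,4,5,5-tetramethyl-1,3,2-dioxaborolan-2-yl)indole-1-carboxylate under Suzuki–Miyaura conditions (PdCl2(dppf), K3PO4, dioxane–water, 70 °C) to give 8.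

Step 1. Alkylation may also take place at the nitrogen next to iodine, giving an isomer mixture that is hard to separate. The fallback fixes the regiochemistry by symmetry followed by selective dehalogenation; it sets out from 1 and returns at 2. Compound 1 is iodinated (I2, KOH, water) to 4,5-diiodo-1H-imidazole F10 (also commercial), whose SEM protection (NaH, SEMCl, THF) can give only one product, 4,5-diiodo-1-SEM-imidazole F11. EtMgBr (THF, 0 °C) selectively exchanges the iodine at C5, next to the SEM-bearing nitrogen, to give bromo(4-iodo-1-SEM-imidazol-5-yl)magnesium F12, and protonation with water gives 2 as a single regioisomer.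

**Further compounds**
F1 | step 4 | 6-bromo-3-iodo-1H-indole | Brc1ccc2c(I)c[nH]c2c1
F2 | step 4 | 6-bromo-3-iodo-1-(triisopropylsilyl)indole | CC(C)[Si](C(C)C)(C(C)C)n1cc(I)c2ccc(Br)cc21
F3 | step 4 | chloro(1-SEM-imidazol-4-yl)magnesium | Cl[Mg]c1cn(COCC[Si](C)(C)C)cn1
F4 | step 4 | chloro(1-SEM-imidazol-4-yl)zinc | Cl[Zn]c1cn(COCC[Si](C)(C)C)cn1
F5 | step 4 | 6-bromo-3-(1-SEM-imidazol-4-yl)-1-(triisopropylsilyl)indole | CC(C)[Si](C(C)C)(C(C)C)n1cc(-c2cn(COCC[Si](C)(C)C)cn2)c2ccc(Br)cc21
F6 | step 4 | 6-bromo-3-(2-lithio-1-SEM-imidazol-4-yl)-1-(triisopropylsilyl)indole | [Li]c1nc(-c2cn([Si](C(C)C)(C(C)C)C(C)C)c3cc(Br)ccc23)cn1COCC[Si](C)(C)C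
F7 | step 4 | chloro{4-[6-bromo-1-(triisopropylsilyl)indol-3-yl]-1-SEM-imidazol-2-yl}zinc | Cl[Zn]c1nc(-c2cn([Si](C(C)C)(C(C)C)C(C)C)c3cc(Br)ccc23)cn1COCC[Si](C)(C)C
F8 | step 4 | tert-butyl 3-{4-[6-bromo-1-(triisopropylsilyl)indol-3-yl]-1-SEM-imidazol-2-yl}indole-1-carboxylate | CC(C)(C)OC(=O)n1cc(-c2nc(-c3cn([Si](C(C)C)(C(C)C)C(C)C)c4cc(Br)ccc34)cn2COCC[Si](C)(C)C)c2ccccc21
F9 | step 3 | 2-iodo-1-SEM-4-[(triethylsilyl)ethynyl]imidazole | CC[Si](CC)(CC)C#Cc1cn(COCC[Si](C)(C)C)c(I)n1
F10 | step 1 | 4,5-diiodo-1H-imidazole | Ic1nc[nH]c1I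
F11 | step 1 | 4,5-diiodo-1-SEM-imidazole | C[Si](C)(C)CCOCn1cnc(I)c1I
F12 | step 1 | bromo(4-iodo-1-SEM-imidazol-5-yl)magnesium | Br[Mg]c1c(I)ncn1COCC[Si](C)(C)C
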